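**Retrosynthetic overview**

1. Target 23 ⇒ (desilylation, acetylation, C9 carbinol by oxazaborolidine reduction, C7=C8 by dehydrogenation) ⇒ spiro trione 19, (1R,5R)-2-oxaspiro[4.5]decane-3,6,9-trione with the protected side chain on C1.
2. Key disconnection: the C4–C5 bond (lactone CH2 to spiro carbon). The lactone ring is closed onto an aromatic ring: the lithium enolate of the C1 acetate adds to the ipso carbon of a Cr(CO)3-bound 2,5-dimethoxyphenyl ring (19 ⇒ 15). Protonation and hydrolysis turn the two ArOMe carbons into the C6 and C9 ketones.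
3. Enabling feature: the carbocycle C5–C10 is a hydroquinone dimethyl ether in disguise (oxygen on C6 and C9, para to each other). C5 is its ipso carbon and carries C1–O, so the C1 acetate reaches C5 through a five-membered ring. Cr(CO)3, placed on one arene face by the C1 hydroxyl, makes C5 electrophilic and leaves only the opposite face open.
4. 15 ⇒ carbinol 13 ⇒ 2,5-dimethoxybenzaldehyde 10 + alkenyl iodide 9 (enantioselective alkenylzinc addition sets C1). 9 comes from 5-bromo-2-methylpent-2-ene 1 by alkynylation, carboalumination–iodination, epoxidation, selenide opening–selenoxide elimination and silylation.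
5. Ring order: the six-membered carbocycle is bought as the arene; the lactone ring is formed in step 9, which at the same time dearomatizes the carbocycle. No other ring is made.

Key step: step 9

Assumption: η-bonded Cr(CO)3 complexes are written in SMILES as the organic ligand and the Cr(CO)3 unit joined by a dot, because SMILES cannot express hapticity or planar chirality; the metal-bearing face is given in the name.
Locants: 2-oxaspiro[4.5]decane numbering of the target is used throughout (C1 lactone CH, O2, C3 lactone C=O, C4 lactone CH2, C5 spiro carbon, C6 ketone, C7=C8, C9 acetoxy carbon, C10 CH2).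

**Route**

Step 1
Reactants: 1 5-bromo-2-methylpent-2-ene
Product: 2 6-methylhept-5-en-1-yne
Conditions: HC≡CLi·H2NCH2CH2NH2, DMSO, 0 °C → rt
Reagents that add atoms: lithium acetylide (ethylenediamine complex), [Li]C#C
Why: SN2 alkylation of lithium acetylide by the primary homoallylic bromide (acetylide alkylation) builds the enyne; no stereo element is involved.

Step 2
Reactants: 2 6-methylhept-5-en-1-yne
Product: 4 (1E)-1-iodo-2,6-dimethylhepta-1,5-diene, via alkenylalane 3 (not isolated)
Conditions: AlMe3 (2 equiv), Cp2ZrCl2 (0.25 equiv), CH2Cl2, 0 °C → rt; then I2, THF, −30 → 0 °C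
Reagents that add atoms: trimethylaluminium, C[Al](C)C; iodine, II
Why: Negishi carboalumination (zirconocene-catalysed syn addition of Me–Al, methyl to the internal carbon) followed by iodinolysis with retention fixes the E trisubstituted iodoalkene that becomes the C1-attached alkene of the side chain.

Step 3
Reactants: 4 (1E)-1-iodo-2,6-dimethylhepta-1,5-diene
Product: 5 rac-3-[(3E)-4-iodo-3-methylbut-3-en-1-yl]-2,2-dimethyloxirane
Conditions: mCPBA, NaHCO3, CH2Cl2, 0 °C
Reagents that add atoms: mCPBA, OOC(=O)c1cccc(Cl)c1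
Why: Prilezhaev epoxidation takes the electron-rich trisubstituted alkene and leaves the iodine-deactivated alkene; the epoxide CH stereocenter is racemic but becomes sp2 in step 4.

Step 4
Reactants: 5 rac-3-[(3E)-4-iodo-3-methylbut-3-en-1-yl]-2,2-dimethyloxirane
Product: 8 (3E,6E)-7-iodo-2,6-dimethylhepta-3,6-dien-2-ol, via hydroxy selenide 6 (not isolated), via selenoxide 7 (not isolated)
Conditions: (PhSe)2, NaBH4, EtOH, rt → 78 °C; then 30% H2O2, THF, 0 °C → rt
Reagents that add atoms: none
Why: Selenide opening–selenoxide elimination of an epoxide (Sharpless–Lauer type): PhSe– opens at the less hindered CH, and the selenoxide eliminates syn, away from the carbinol carbon, to give the E allylic tertiary alcohol.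

Step 5
Reactants: 8 (3E,6E)-7-iodo-2,6-dimethylhepta-3,6-dien-2-ol
Product: 9 triethyl{[(3E,6E)-7-iodo-2,6-dimethylhepta-3,6-dien-2-yl]oxy}silane
Conditions: Et3SiOTf, 2,6-lutidine, CH2Cl2, −78 → 0 °C
Reagents that add atoms: triethylsilyl triflate, CC[Si](CC)(CC)OS(=O)(=O)C(F)(F)F
Why: Silylation of the hindered tertiary alcohol with the silyl triflate protects it against the organolithium, amide-base and acid steps that follow.

Step 6
Reactants: 9 triethyl{[(3E,6E)-7-iodo-2,6-dimethylhepta-3,6-dien-2-yl]oxy}silane; 10 2,5-dimethoxybenzaldehyde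
Product: 13 (1R,2E,5E)-1-(2,5-dimethoxyphenyl)-3,7-dimethyl-7-(triethylsilyloxy)octa-2,5-dien-1-ol, via alkenyllithium 11 (not isolated), via alkenyl(ethyl)zinc 12 (not isolated)
Conditions: 9, t-BuLi (2 equiv), Et2O, −78 °C; EtZnCl, −78 → 0 °C; N,N,N',N'-tetraethylethylenediamine; (+)-3-exo-morpholinoisoborneol ((+)-MIB, 10 mol %), 10, toluene, 0 °C
Reagents that add atoms: none
Why: Iodine–lithium exchange with retention, transmetalation to zinc and amino-alcohol (MIB)-catalysed enantioselective alkenylzinc addition to the Re face of the aryl aldehyde should set the C1 carbinol as R (the ligand antipode of the one that gives S carbinols), the diamine masking lithium salts to suppress the racemic background.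

Step 7
Reactants: 13 (1R,2E,5E)-1-(2,5-dimethoxyphenyl)-3,7-dimethyl-7-(triethylsilyloxy)octa-2,5-dien-1-ol
Product: 14 tricarbonyl(η6-arene)chromium complex of 13, Cr(CO)3 on the arene face that bears the C1 hydroxyl when C1–H lies in the ring plane beside the 2-OMe group
Conditions: (η6-naphthalene)Cr(CO)3 (1.3 equiv), THF (3 equiv), Et2O, 70 °C, sealed tube, dark
Reagents that add atoms: (η6-naphthalene)tricarbonylchromium, c1ccc2ccccc2c1.O=C=[Cr](=C=O)=C=O
Why: Arene exchange from the labile naphthalene complex is steered by the benzylic hydroxyl: in the rotamer with C1–H eclipsing the ortho methoxy group (least 1,3-allylic strain) the OH delivers Cr(CO)3 to its own face while the dienyl chain shields the other, which sets the planar chirality.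

Step 8
Reactants: 14 tricarbonyl(η6-arene)chromium complex of 13
Product: 15 tricarbonyl(η6-arene)chromium complex of (1R,2E,5E)-1-(2,5-dimethoxyphenyl)-3,7-dimethyl-7-(triethylsilyloxy)octa-2,5-dien-1-yl acetate, same metal face as 14
Conditions: Ac2O, DMAP (cat.), Et3N, CH2Cl2, 0 °C
Reagents that add atoms: acetic anhydride, CC(=O)OC(C)=O
Why: DMAP-catalysed acetylation puts the two-carbon nucleophile on the C1 oxygen without touching the stereocenter or the complex.

Step 9
Reactants: 15 tricarbonyl(η6-arene)chromium complex of the C1 acetate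
Product: 19 (1R,5R)-1-[(1E,4E)-2,6-dimethyl-6-(triethylsilyloxy)hepta-1,4-dien-1-yl]-2-oxaspiro[4.5]decane-3,6,9-trione, via lithium enolate 16 (not isolated), via cyclohexadienyl chromate 17 (not isolated), via bis(enol ether) 18 (not isolated)
Conditions: LiN(SiMe3)2 (1.2 equiv), THF–DMPU, −78 → −40 °C; CF3CO2H (5 equiv), −78 → 0 °C; CO (5 bar), rt; then (CO2H)2, THF–H2O, 0 °C → rt
Reagents that add atoms: water, O
Why: LiN(SiMe3)2 removes an acetate CH3 proton (ring and benzylic C–H are left alone by this weaker amide base) and the lithium enolate 16 adds through carbon to the ipso carbon of the π-bound ring, made electrophilic by Cr(CO)3, to give the anionic η5-cyclohexadienyl complex 17; protonation at the unsubstituted dienyl terminus (future C10), displacement of the diene by CO and hydrolysis of the two methyl enol ethers of 18 then give the C6 and C9 ketones. The closest known reaction type is the Semmelhack nucleophilic addition of lithium ester enolates and of tethered carbanions (ipso spirocyclisation) to (arene)Cr(CO)3 complexes, followed by protonation and enol ether hydrolysis of methoxy-substituted adducts. The lactone ring closes in a 5-exo-trig mode by C4–C5 bond formation, the enolate being held on C1 through the ester oxygen next to the attacked ipso carbon. The only new stereocenter, C5, is controlled by the metal: the nucleophile must enter on the face opposite to Cr(CO)3, and because that face was fixed relative to C1 in step 7 the ester oxygen swings to the free face with C1–H on the C10 side and the side chain on the C6 side, which is the (5R) configuration of the target. The step needs ipso attack rather than attack at the neighbouring unsubstituted ring carbon (six-membered ring) and needs the enolate to survive; the kinetic preference for five-membered spiro closure at −78 °C, the poor reversibility of ester enolate addition and the low temperature (no Ireland–Claisen shift) should secure both.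

Step 10
Reactants: 19 (1R,5R)-spiro trione
Product: 20 (1R,5R)-1-[(1E,4E)-2,6-dimethyl-6-(triethylsilyloxy)hepta-1,4-dien-1-yl]-2-oxaspiro[4.5]dec-7-ene-3,6,9-trione
Conditions: IBX, 4-methoxypyridine N-oxide, DMSO, 25 °C
Reagents that add atoms: none
Why: IBX-mediated α,β-dehydrogenation of a ketone installs the C7=C8 alkene between the two carbonyls; since C5 is quaternary, no other alkene and no quinone can form.

Step 11
Reactants: 20 (1R,5R)-enetrione
Product: 21 (1R,5R,9S)-9-hydroxy-1-[(1E,4E)-2,6-dimethyl-6-(triethylsilyloxy)hepta-1,4-dien-1-yl]-2-oxaspiro[4.5]dec-7-ene-3,6-dione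
Conditions: (R)-B-methyl oxazaborolidine from diphenylprolinol ((R)-Me-CBS, 0.3 equiv), catecholborane (1.5 equiv), toluene, −78 °C
Reagents that add atoms: none
Why: Corey–Bakshi–Shibata reduction: the catalyst delivers hydride to the C9 carbonyl with the C7=C8 alkene as the large and C10H2 as the small group (same sense as (S)-catalyst → (R)-1-phenylethanol, hence (R)-catalyst → 9S), while the C6 carbonyl next to the quaternary C5 should react more slowly.

Step 12
Reactants: 21 (1R,5R,9S)-allylic alcohol
Product: 22 (1R,5R,9S)-1-[(1E,4E)-2,6-dimethyl-6-(triethylsilyloxy)hepta-1,4-dien-1-yl]-3,6-dioxo-2-oxaspiro[4.5]dec-7-en-9-yl acetate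
Conditions: Ac2O, DMAP (cat.), pyridine, CH2Cl2, 0 °C
Reagents that add atoms: acetic anhydride, CC(=O)OC(C)=O
Why: DMAP-catalysed acetylation of the secondary allylic alcohol proceeds with retention at C9.

Step 13
Reactants: 22 (1R,5R,9S)-silyl-protected acetate
Product: 23 (1R,5R,9S)-1-[(1E,4E)-6-hydroxy-2,6-dimethylhepta-1,4-dien-1-yl]-3,6-dioxo-2-oxaspiro[4.5]dec-7-en-9-yl acetate (target)
Conditions: HF·pyridine, pyridine, THF, 0 °C
Reagents that add atoms: none
Why: Fluoride-mediated cleavage of the tertiary triethylsilyl ether under buffered conditions should leave the acetate, the lactone and the enone intact.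

**Compound list**

1 | 5-bromo-2-methylpent-2-ene | CC(C)=CCCBr | starting material
2 | 6-methylhept-5-en-1-yne | C#CCCC=C(C)C | intermediate
3 | [(1E)-2,6-dimethylhepta-1,5-dien-1-yl]dimethylalumane (not isolated) | C[Al](C)/C=C(\C)CCC=C(C)C | intermediate
4 | (1E)-1-iodo-2,6-dimethylhepta-1,5-diene | I/C=C(\C)CCC=C(C)C | intermediate
5 | rac-3-[(3E)-4-iodo-3-methylbut-3-en-1-yl]-2,2-dimethyloxirane | I/C=C(\C)CCC1OC1(C)C | intermediate
6 | rac-(6E)-7-iodo-2,6-dimethyl-3-(phenylselanyl)hept-6-en-2-ol (not isolated) | I/C=C(\C)CCC([Se]c1ccccc1)C(C)(C)O | intermediate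
7 | rac-(6E)-7-iodo-2,6-dimethyl-3-(phenylseleninyl)hept-6-en-2-ol (not isolated) | I/C=C(\C)CCC([Se](=O)c1ccccc1)C(C)(C)O | intermediate
8 | (3E,6E)-7-iodo-2,6-dimethylhepta-3,6-dien-2-ol | I/C=C(\C)C/C=C/C(C)(C)O | intermediate
9 | triethyl{[(3E,6E)-7-iodo-2,6-dimethylhepta-3,6-dien-2-yl]oxy}silane | I/C=C(\C)C/C=C/C(C)(C)O[Si](CC)(CC)CC | intermediate
10 | 2,5-dimethoxybenzaldehyde | COc1ccc(OC)c(C=O)c1 | starting material
11 | [(1E,4E)-2,6-dimethyl-6-(triethylsilyloxy)hepta-1,4-dien-1-yl]lithium (not isolated) | [Li]/C=C(\C)C/C=C/C(C)(C)O[Si](CC)(CC)CC | intermediate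
12 | [(1E,4E)-2,6-dimethyl-6-(triethylsilyloxy)hepta-1,4-dien-1-yl](ethyl)zinc (not isolated) | CC[Zn]/C=C(\C)C/C=C/C(C)(C)O[Si](CC)(CC)CC | intermediate
13 | (1R,2E,5E)-1-(2,5-dimethoxyphenyl)-3,7-dimethyl-7-(triethylsilyloxy)octa-2,5-dien-1-ol | O[C@@H](c1cc(OC)ccc1OC)/C=C(\C)C/C=C/C(C)(C)O[Si](CC)(CC)CC | intermediate
14 | tricarbonyl(η6-arene)chromium complex of 13, Cr on the face of the C1 hydroxyl (C1–H beside 2-OMe) | O[C@@H](c1cc(OC)ccc1OC)/C=C(\C)C/C=C/C(C)(C)O[Si](CC)(CC)CC.O=C=[Cr](=C=O)=C=O | intermediate
15 | tricarbonyl(η6-arene)chromium complex of the C1 acetate of 13, same face | CC(=O)O[C@@H](c1cc(OC)ccc1OC)/C=C(\C)C/C=C/C(C)(C)O[Si](CC)(CC)CC.O=C=[Cr](=C=O)=C=O | intermediate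
16 | lithium enolate of 15 (not isolated) | [Li]OC(=C)O[C@@H](c1cc(OC)ccc1OC)/C=C(\C)C/C=C/C(C)(C)O[Si](CC)(CC)CC.O=C=[Cr](=C=O)=C=O | intermediate
17 | lithium tricarbonyl[η5-(1R,5R)-6,9-dimethoxy-3-oxo-1-(side chain)-2-oxaspiro[4.5]deca-6,8-dien-10-yl]chromate, Cr anti to C4 (not isolated) | COC1=CC=C(OC)[C@@]2(CC(=O)O[C@@H]2/C=C(\C)C/C=C/C(C)(C)O[Si](CC)(CC)CC)[CH-]1.[Li+].O=C=[Cr](=C=O)=C=O | intermediate
18 | (1R,5R)-6,9-dimethoxy-1-[(1E,4E)-2,6-dimethyl-6-(triethylsilyloxy)hepta-1,4-dien-1-yl]-2-oxaspiro[4.5]deca-6,8-dien-3-one (not isolated) | COC1=CC=C(OC)[C@@]2(CC(=O)O[C@@H]2/C=C(\C)C/C=C/C(C)(C)O[Si](CC)(CC)CC)C1 | intermediate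
19 | (1R,5R)-1-[(1E,4E)-2,6-dimethyl-6-(triethylsilyloxy)hepta-1,4-dien-1-yl]-2-oxaspiro[4.5]decane-3,6,9-trione | O=C1CCC(=O)[C@@]2(CC(=O)O[C@@H]2/C=C(\C)C/C=C/C(C)(C)O[Si](CC)(CC)CC)C1 | intermediate
20 | (1R,5R)-1-[(1E,4E)-2,6-dimethyl-6-(triethylsilyloxy)hepta-1,4-dien-1-yl]-2-oxaspiro[4.5]dec-7-ene-3,6,9-trione | O=C1C=CC(=O)[C@@]2(CC(=O)O[C@@H]2/C=C(\C)C/C=C/C(C)(C)O[Si](CC)(CC)CC)C1 | intermediate
21 | (1R,5R,9S)-9-hydroxy-1-[(1E,4E)-2,6-dimethyl-6-(triethylsilyloxy)hepta-1,4-dien-1-yl]-2-oxaspiro[4.5]dec-7-ene-3,6-dione | O[C@@H]1C=CC(=O)[C@@]2(CC(=O)O[C@@H]2/C=C(\C)C/C=C/C(C)(C)O[Si](CC)(CC)CC)C1 | intermediate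
22 | (1R,5R,9S)-1-[(1E,4E)-2,6-dimethyl-6-(triethylsilyloxy)hepta-1,4-dien-1-yl]-3,6-dioxo-2-oxaspiro[4.5]dec-7-en-9-yl acetate | CC(=O)O[C@@H]1C=CC(=O)[C@@]2(CC(=O)O[C@@H]2/C=C(\C)C/C=C/C(C)(C)O[Si](CC)(CC)CC)C1 | intermediate
23 | (1R,5R,9S)-1-[(1E,4E)-6-hydroxy-2,6-dimethylhepta-1,4-dien-1-yl]-3,6-dioxo-2-oxaspiro[4.5]dec-7-en-9-yl acetate | CC(=O)O[C@@H]1C=CC(=O)[C@@]2(CC(=O)O[C@@H]2/C=C(\C)C/C=C/C(C)(C)O)C1 | target

**Step count and risks**

Total step count: 13. Longest linear sequence: 13 steps (1 → 23); aldehyde 10 is bought and enters at step 6.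

Steps most likely to fail:

1. Step 9 (key step). The enolate may add to the unsubstituted ring carbon next to the ipso carbon (six-membered ring closure). The rotamer needed for ipso attack (side chain beside the 2-OMe group) may be too strained. The adduct may revert, or the benzylic position may be deprotonated, before protonation. Fallback (temporary silyl block; directed lithiation of arene–Cr(CO)3 complexes, silyl blocking and protodesilylation are known): it sets out from 14.
   - n-BuLi (2.2 equiv, THF, −78 °C) should give the O,C-dilithio complex F1, lithiated at the ring carbon flanked by the 5-OMe group and the carbinol-bearing carbon.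
   - Me3SiCl then gives the O,C-bis(trimethylsilyl) complex F2; K2CO3/MeOH frees the carbinol to give the ring-silylated alcohol complex F3; Ac2O/DMAP gives the ring-silylated acetate complex F4.
   - Under the conditions of step 9 the ring-silylated lithium enolate F5 cannot reach the blocked ortho carbon, and the SiMe3 group, by 1,3-allylic strain, holds C1–H on its own side, which is the rotamer needed for ipso attack.
   - The silylated cyclohexadienyl chromate F6 is protonated and freed from the metal as the 10-silyl bis(enol ether) F7. The acid hydrolysis removes the silyl group (protodesilylation next to the emerging C9 carbonyl) together with the enol ethers, and the sequence comes back to the route at 19.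

2. Step 7. Metal delivery may show poor facial selectivity (hydroxyl direction losing against undirected arene exchange), which would scramble the relation between C1 and the later C5. Fallback (planar chirality first, carbinol second; acetal complexation, resolution of ortho-substituted benzaldehyde complexes through amino-alcohol imines and exo addition of organolithiums are known): it sets out from 10.
   - HC(OMe)3/TsOH gives the dimethyl acetal F8; Cr(CO)6 in Bu2O–THF at reflux gives the acetal complex F9; aqueous HCl gives the racemic aldehyde complex F10.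
   - Condensation with L-valinol gives diastereomeric imine complexes that are separated by chromatography. The wanted imine complex F11 is hydrolysed back to F10 as a single planar enantiomer.
   - Alkenyllithium 11 (from 9 as in step 6) then adds at −78 °C to the carbonyl, which lies anti to the ortho OMe group, from the face away from Cr(CO)3. This should give the carbinol and the metal face in the required relation, and the sequence comes back to the route at 14.

3. Step 11. Reduction may occur at the wrong carbonyl (C6) or with insufficient facial selectivity if the substrate bias opposes the catalyst. Fallback (substrate-controlled and stereoconvergent): it sets out from 20.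
   - Luche reduction (NaBH4, CeCl3·7H2O, MeOH, −78 °C) should reduce only the less hindered C9 carbonyl and give 21 together with its C9 epimer, the (9R)-alcohol F12.
   - After separation 21 goes on through step 12, and F12 is converted by a Mitsunobu reaction with acetic acid (PPh3, DIAD, inversion at C9) into the same acetate, so that both epimers come back to the route at 22.

Further compounds
F1 | step 9 | O,C-dilithio derivative of 14 (lithium alkoxide, lithium on the ring carbon between C5-OMe and the carbinol-bearing carbon) | [Li]O[C@@H](c1c([Li])c(OC)ccc1OC)/C=C(\C)C/C=C/C(C)(C)O[Si](CC)(CC)CC.O=C=[Cr](=C=O)=C=O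
F2 | step 9 | O,C-bis(trimethylsilyl) derivative of 14 | C[Si](C)(C)O[C@@H](c1c([Si](C)(C)C)c(OC)ccc1OC)/C=C(\C)C/C=C/C(C)(C)O[Si](CC)(CC)CC.O=C=[Cr](=C=O)=C=O
F3 | step 9 | ring-silylated alcohol complex (6-trimethylsilyl analogue of 14) | O[C@@H](c1c([Si](C)(C)C)c(OC)ccc1OC)/C=C(\C)C/C=C/C(C)(C)O[Si](CC)(CC)CC.O=C=[Cr](=C=O)=C=O
F4 | step 9 | ring-silylated acetate complex (6-trimethylsilyl analogue of 15) | CC(=O)O[C@@H](c1c([Si](C)(C)C)c(OC)ccc1OC)/C=C(\C)C/C=C/C(C)(C)O[Si](CC)(CC)CC.O=C=[Cr](=C=O)=C=O
F5 | step 9 | ring-silylated lithium enolate complex | [Li]OC(=C)O[C@@H](c1c([Si](C)(C)C)c(OC)ccc1OC)/C=C(\C)C/C=C/C(C)(C)O[Si](CC)(CC)CC.O=C=[Cr](=C=O)=C=O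
F6 | step 9 | 10-trimethylsilyl analogue of chromate 17 | COC1=CC=C(OC)[C@@]2(CC(=O)O[C@@H]2/C=C(\C)C/C=C/C(C)(C)O[Si](CC)(CC)CC)[C-]1[Si](C)(C)C.[Li+].O=C=[Cr](=C=O)=C=O
F7 | step 9 | 10-trimethylsilyl analogue of bis(enol ether) 18 (either C10 epimer) | COC1=CC=C(OC)[C@@]2(CC(=O)O[C@@H]2/C=C(\C)C/C=C/C(C)(C)O[Si](CC)(CC)CC)C1[Si](C)(C)C
F8 | step 7 | 2-(dimethoxymethyl)-1,4-dimethoxybenzene | COC(OC)c1cc(OC)ccc1OC
F9 | step 7 | tricarbonyl[η6-2-(dimethoxymethyl)-1,4-dimethoxybenzene]chromium | COC(OC)c1cc(OC)ccc1OC.O=C=[Cr](=C=O)=C=O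
F10 | step 7 | tricarbonyl(η6-2,5-dimethoxybenzaldehyde)chromium (first racemic, then one planar enantiomer) | COc1ccc(OC)c(C=O)c1.O=C=[Cr](=C=O)=C=O
F11 | step 7 | L-valinol imine of F10 (the diastereomer that is kept) | COc1ccc(OC)c(/C=N/[C@@H](C(C)C)CO)c1.O=C=[Cr](=C=O)=C=O
F12 | step 11 | (1R,5R,9R)-9-hydroxy-1-[(1E,4E)-2,6-dimethyl-6-(triethylsilyloxy)hepta-1,4-dien-1-yl]-2-oxaspiro[4.5]dec-7-ene-3,6-dione | O[C@H]1C=CC(=O)[C@@]2(CC(=O)O[C@@H]2/C=C(\C)C/C=C/C(C)(C)O[Si](CC)(CC)CC)C1
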